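**Retrosynthetic overview**
- No aryl–CH2 bond is ever made. The bridge CH2 is C3 of dimethyl glutarate, and both benzene rings are grown outward from that C5 chain in two directions.
- Target ⇒ bis(resorcinol monomethyl ether)methane, by double Friedel–Crafts C‑acetylation with in‑situ cleavage of the ortho OMe groups.
- Both benzene rings ⇒ 1,3‑bis(4‑methoxy‑2‑pyron‑6‑yl)propane. This is the key step, a two‑directional pyrone → phloroglucinol ether isomerisation (methoxide ring opening, then Dieckmann closure).
- Bis‑pyrone ⇒ bis(3,5‑dioxo ester) ⇒ dimethyl glutarate + 2 × methyl 3‑oxopentanoate, by double dianion γ‑acylation.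
- Ring order: the two 2‑pyrone rings form together (step 2) and are then converted together into the two benzene rings (step 4).

**Assumption:** the target SMILES has no stereocentre, stereogenic axis or stereogenic double bond. The molecule is achiral, so there is no enantiomer to select and the route delivers that single compound.

**Step 1**
Reactants: 1 methyl 3-oxopentanoate (4.4 equiv); 2 dimethyl glutarate (1 equiv)
Product: 4 dimethyl 4,10-dimethyl-3,5,9,11-tetraoxotridecanedioate, via Weiler dianion 3 (not isolated)
Conditions: NaH (4.4 equiv), THF, 0 °C; n-BuLi (4.4 equiv), 0 °C; add 2, 0 °C → rt; cold 2 M HCl; excess 1 distilled off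
Reagents that add atoms: none
Why: Weiler dianion γ‑acylation (crossed Claisen condensation): 3 has a single, highly nucleophilic γ‑carbanion, glutarate cannot undergo Dieckmann self‑closure, the second equivalent of 3 per ester absorbs the acidic proton of each new β‑diketone, and the two CH(Me) centres are enolisable, form as a mixture and disappear in step 2.

**Step 2**
Reactants: 4 dimethyl 4,10-dimethyl-3,5,9,11-tetraoxotridecanedioate
Product: 5 6,6'-(propane-1,3-diyl)bis(4-hydroxy-5-methyl-2H-pyran-2-one)
Conditions: DBU (2.5 equiv), PhMe, reflux; 1 M HCl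
Reagents that add atoms: none
Why: Base‑induced enol lactonisation of a 3,5‑dioxo ester (the standard 4‑hydroxy‑2‑pyrone synthesis): each C5/C9 enolate oxygen closes on its methyl ester, the ketones are protected from aldol chemistry as β‑diketonates, and the acidic pyrone is the thermodynamic sink.

**Step 3**
Reactants: 5 6,6'-(propane-1,3-diyl)bis(4-hydroxy-5-methyl-2H-pyran-2-one)
Product: 6 6,6'-(propane-1,3-diyl)bis(4-methoxy-5-methyl-2H-pyran-2-one)
Conditions: Me2SO4 (2.4 equiv), K2CO3 (3 equiv), acetone, reflux
Reagents that add atoms: dimethyl sulfate, COS(=O)(=O)OC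
Why: Williamson‑type O‑methylation of the vinylogous acid, which for 3‑unsubstituted pyrones gives the 4‑methoxy‑2‑pyrone rather than the 2‑methoxy‑4‑pyrone and removes the acidic OH whose anion would block methoxide attack in step 4.

**Step 4 (key step)**
Reactants: 6 6,6'-(propane-1,3-diyl)bis(4-methoxy-5-methyl-2H-pyran-2-one)
Product: 8 2,2'-methylenebis(5-methoxy-4-methylbenzene-1,3-diol), via ring-opened bis(methoxyenoate) 7 (not isolated)
Conditions: NaOMe (8 equiv), dry MeOH, 185 °C, sealed autoclave, N2; cold 1 M HCl to pH 4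
Reagents that add atoms: none
Why: Proposed new method: methoxide opens each lactone at C2 to the (E)-3-methoxy-5-oxo-2-enoate 7, which holds the ester and the ketone arm cis on the double bond; the ketone enolate at the glutarate‑derived CH2 then closes on the ester (Dieckmann/Claisen cyclisation), and loss of methoxide with tautomerisation gives the phenolate as an irreversible sink, exchange of the 4‑OMe with solvent being degenerate; the closest known reaction type is the NaOMe/MeOH isomerisation at about 185 °C of 4‑methoxy‑6‑methyl‑2‑pyrone to phloroglucinol monomethyl ether, here run twice in one molecule and with a CH2R instead of a CH3 nucleophile; no stereocentre is formed.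

**Step 5**
Reactants: 8 2,2'-methylenebis(5-methoxy-4-methylbenzene-1,3-diol)
Product: 10 3,3'-methylenebis(2,4,6-trihydroxy-5-methylacetophenone), via diacetyl dimethyl ether 9 (not isolated)
Conditions: AcCl (2.4 equiv), AlCl3 (10 equiv), PhCl, 0 °C → rt, then 75 °C; ice/2 M HCl
Reagents that add atoms: acetyl chloride, CC(=O)Cl
Why: Friedel–Crafts acylation at the only free position of each ring (ortho to OH and OMe, para to OH) with preformed acylium complex at 0 °C, followed by chelation‑assisted AlCl3 cleavage of the hindered OMe ortho to the new ketone, at which stage the acylated, aluminium‑chelated rings are too deactivated to lose the bridge by retro‑Friedel–Crafts reaction.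

**Compound list**
1 | methyl 3-oxopentanoate | CCC(=O)CC(=O)OC | starting material
2 | dimethyl glutarate (dimethyl pentanedioate) | COC(=O)CCCC(=O)OC | starting material
3 | sodium lithium α,γ-dianion of methyl 3-oxopentanoate (Weiler dianion) | [Na+].[Li+].COC(=O)[CH-]C(=O)[CH-]C | intermediate
4 | dimethyl 4,10-dimethyl-3,5,9,11-tetraoxotridecanedioate (keto–enol mixture, labile CH(Me) centres unspecified) | COC(=O)CC(=O)C(C)C(=O)CCCC(=O)C(C)C(=O)CC(=O)OC | intermediate
5 | 6,6'-(propane-1,3-diyl)bis(4-hydroxy-5-methyl-2H-pyran-2-one) | CC1=C(CCCC2=C(C)C(O)=CC(=O)O2)OC(=O)C=C1O | intermediate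
6 | 6,6'-(propane-1,3-diyl)bis(4-methoxy-5-methyl-2H-pyran-2-one) | COC1=CC(=O)OC(CCCC2=C(C)C(OC)=CC(=O)O2)=C1C | intermediate
7 | dimethyl (2E,11E)-3,11-dimethoxy-4,10-dimethyl-5,9-dioxotrideca-2,11-dienedioate (labile CH(Me) centres unspecified) | COC(=O)/C=C(/OC)C(C)C(=O)CCCC(=O)C(C)/C(OC)=C\C(=O)OC | intermediate
8 | 2,2'-methylenebis(5-methoxy-4-methylbenzene-1,3-diol) | COc1cc(O)c(Cc2c(O)cc(OC)c(C)c2O)c(O)c1C | intermediate
9 | 3,3'-methylenebis(2,4-dihydroxy-6-methoxy-5-methylacetophenone) | COc1c(C)c(O)c(Cc2c(O)c(C)c(OC)c(C(C)=O)c2O)c(O)c1C(C)=O | intermediate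
10 | 3,3'-methylenebis(2,4,6-trihydroxy-5-methylacetophenone), CNP0190887.0, achiral | CC(=O)c1c(O)c(C)c(O)c(Cc2c(O)c(C)c(O)c(C(C)=O)c2O)c1O | target

**Total step count:** 5. **Longest linear sequence:** 5 (from 1 or 2).

**Three steps most likely to fail**

**Step 4 (highest risk).**
- Failure modes: the stabilised C4/C10 carbanions of 7 can add to the 1,5‑related ketone of the other half, giving a six‑ring aldol that may dehydrate. The esters can also be lost by O‑alkyl cleavage and decarboxylation at 185 °C.
- Fallback: it sets out from 2 and comes back at 10. It keeps glutarate as the bridge but makes both benzene rings directly by a double Effenberger‑type C,C‑diacylation.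
- Compound 2 is converted with MeNH(OMe)·HCl/i‑PrMgCl (THF, −10 °C) into N1,N5-dimethoxy-N1,N5-dimethylpentanediamide F1, and EtMgBr (THF, 0 °C) gives nonane-3,7-dione F2.
- HC(OMe)3 with cat. TsOH in MeOH gives 3,3,7,7-tetramethoxynonane F3. Acid‑catalysed cracking at about 140 °C, with distillation of the alcohol, gives 3,7-dimethoxynona-2,7-diene F4. Any regio‑ or E/Z mixture converges, because both α‑carbons of each masked ketone end up acylated.
- Malonyl dichloride (2.1 equiv, Et2O, −20 °C → rt) closes both rings to 2,2'-methylenebis(4-methylbenzene-1,3,5-triol) F5. Ac2O/BF3·OEt2 (0 → 40 °C, then aqueous MeOH) acetylates the one free position of each ring to give 10.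

**Step 5.**
- Failure mode: before acylation the very electron‑rich diarylmethane 8 can be ipso‑protonated and lose its bridge by retro‑Friedel–Crafts reaction, with scrambling to the other free position.
- Fallback: it sets out from 8 and comes back at 10. It introduces the acetyl groups by carbanion chemistry instead of electrophilic substitution.
- MeI/K2CO3/DMF gives bis(2,4,6-trimethoxy-3-methylphenyl)methane F6, and NBS (2 equiv, MeCN, 0 °C) gives bis(3-bromo-2,4,6-trimethoxy-5-methylphenyl)methane F7.
- n‑BuLi (THF, −78 °C) gives bis(3-lithio-2,4,6-trimethoxy-5-methylphenyl)methane F8. A quench with N‑methoxy‑N‑methylacetamide gives 3,3'-methylenebis(2,4,6-trimethoxy-5-methylacetophenone) F9.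
- BBr3 (excess, CH2Cl2, −78 °C → rt) removes all six methyl groups from the now deactivated rings to give 10.

**Step 1.**
- Failure modes: the dianion may enolise 2, the reaction may stop at mono‑acylation, or the mono‑acylated β‑diketonate may close onto the distal ester.
- Fallback: it sets out from 1 and comes back at 4. It replaces strongly basic dianion chemistry by a neutral Mukaiyama/Chan‑diene γ‑acylation.
- Compound 1 with TMSCl/Et3N gives methyl 3-(trimethylsilyloxy)pent-2-enoate F10. LDA then TMSCl (THF, −78 °C) gives 1-methoxy-1,3-bis(trimethylsilyloxy)penta-1,3-diene F11.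
- Two equivalents of F11 react at the terminal carbon with commercial glutaryl dichloride (CH2Cl2, −78 → 20 °C), and an aqueous work‑up gives 4.

**Further compounds**
F1 | step 4 | N1,N5-dimethoxy-N1,N5-dimethylpentanediamide | CON(C)C(=O)CCCC(=O)N(C)OC
F2 | step 4 | nonane-3,7-dione | CCC(=O)CCCC(=O)CC
F3 | step 4 | 3,3,7,7-tetramethoxynonane | CCC(OC)(OC)CCCC(OC)(OC)CC
F4 | step 4 | 3,7-dimethoxynona-2,7-diene (isomer mixture) | CC=C(OC)CCCC(OC)=CC
F5 | step 4 | 2,2'-methylenebis(4-methylbenzene-1,3,5-triol) | Cc1c(O)cc(O)c(Cc2c(O)cc(O)c(C)c2O)c1O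
F6 | step 5 | bis(2,4,6-trimethoxy-3-methylphenyl)methane | COc1cc(OC)c(Cc2c(OC)cc(OC)c(C)c2OC)c(OC)c1C
F7 | step 5 | bis(3-bromo-2,4,6-trimethoxy-5-methylphenyl)methane | COc1c(Br)c(OC)c(Cc2c(OC)c(Br)c(OC)c(C)c2OC)c(OC)c1C
F8 | step 5 | bis(3-lithio-2,4,6-trimethoxy-5-methylphenyl)methane | COc1c([Li])c(OC)c(Cc2c(OC)c([Li])c(OC)c(C)c2OC)c(OC)c1C
F9 | step 5 | 3,3'-methylenebis(2,4,6-trimethoxy-5-methylacetophenone) | COc1c(C(C)=O)c(OC)c(Cc2c(OC)c(C(C)=O)c(OC)c(C)c2OC)c(OC)c1C
F10 | step 1 | methyl 3-(trimethylsilyloxy)pent-2-enoate | CCC(O[Si](C)(C)C)=CC(=O)OC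
F11 | step 1 | 1-methoxy-1,3-bis(trimethylsilyloxy)penta-1,3-diene | CC=C(O[Si](C)(C)C)C=C(OC)O[Si](C)(C)C
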